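## Retrosynthetic overview

- The ester bond is cut last: the target comes from a ring A allylic alcohol carrying a silyl-masked diosphenol and a TBS-protected (2E,4E,6R)-6-(hydroxymethyl)octa-2,4-dienoic acid (from butanal and formaldehyde by organocatalytic hydroxymethylation and vinylogous HWE olefination).
- The diosphenol comes from enolate autoxidation, the ring A alkene from quinone dehydrogenation of the ring B enone, and the carbinol from equatorial hydride delivery to a ring A ketone.
- Key disconnection: the six-membered ring A ketone comes from a 1-vinylcyclopentanol by a hydrogen-atom-transfer-initiated semipinacol ring expansion (1,2-shift of the quaternary carbon), which forms the bond between the two methyl-bearing carbons and sets the secondary methyl centre.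
- The vinyl carbinol comes from the Hajos–Parrish ketone, made from 2-methylcyclopentane-1,3-dione and methyl vinyl ketone; the proline aldol sets the quaternary centre.
- Ring order: ring B is annulated first onto the cyclopentane; ring A is made last by expanding that cyclopentane from five to six members.

Assumption: the bicyclic naphthalenone compounds are named with one fixed naphthalene numbering (C4a quaternary, C5 CHMe, C6 carbinol or ester carbon, C2 ring B carbonyl, C3 enol carbon), also where lowest-locant rules would renumber.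

## Route

Step 1
Reactants: 1 2-methylcyclopentane-1,3-dione; 2 but-3-en-2-one (methyl vinyl ketone)
Product: 5 (S)-7a-methyl-2,3,7,7a-tetrahydro-1H-indene-1,5(6H)-dione (Hajos–Parrish ketone), via Michael triketone 3 (not isolated), via cis-fused aldol ketol 4 (not isolated)
Conditions: 2 (1.3 equiv), AcOH (cat.), H2O, 70 °C; then (S)-proline (3 mol%), DMF, 20 °C; then H2SO4 (cat.), DMF, 95 °C
Reagents that add atoms: none
Why: Michael addition followed by the proline-catalysed Hajos–Parrish–Eder–Sauer–Wiechert intramolecular aldol and acid dehydration (Robinson-type annulation), in which the (S)-proline enamine attacks one of the two enantiotopic ring carbonyls and fixes the quaternary centre as 7aS (about 93–95% ee, raised by crystallisation), leaving the cyclopentanone that is expanded later.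

Step 2
Reactants: 5 (S)-Hajos–Parrish ketone
Product: 6 (1R,7aS)-1-ethenyl-1-hydroxy-7a-methyl-1,2,3,6,7,7a-hexahydro-5H-inden-5-one
Conditions: CH2=CHMgBr (1.05 equiv, slow addition), THF, −78 °C; then H2O
Reagents that add atoms: vinylmagnesium bromide, C=C[Mg]Br
Why: Grignard 1,2-addition, expected to favour the saturated cyclopentanone because it is more electrophilic than the conjugated, beta,beta-disubstituted enone carbonyl, with attack from the face opposite the angular methyl as with 17-oxo steroids (this carbinol centre is erased in step 3).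

Step 3
Reactants: 6 (1R,7aS)-1-ethenyl-1-hydroxy-7a-methyl-1,2,3,6,7,7a-hexahydro-5H-inden-5-one
Product: 7 (4aR,5R)-4a,5-dimethyl-4,4a,7,8-tetrahydronaphthalene-2,6(3H,5H)-dione
Conditions: Co(salen′) (5 mol%; salen′ = dianion of (R,R)-N,N′-bis(3,5-di-tert-butylsalicylidene)cyclohexane-1,2-diamine, divalent cobalt), N-fluoro-2,4,6-trimethylpyridinium triflate (1.2 equiv), PhSiH3 (1.2 equiv), PhCF3, 0 °C to 20 °C
Reagents that add atoms: none
Why: Proposed new method: a cobalt hydride made from the salen complex, the N–F oxidant and the silane transfers a hydrogen atom to the terminal vinyl carbon (the electron-poor trisubstituted enone is a much poorer acceptor), the secondary radical is captured and oxidised to an alkylcobalt species (tetravalent cobalt) that acts as a secondary cation equivalent, and the quaternary ring carbon (the bulkiest carbinol substituent, so anti to the cobalt fragment, and the best migrating group) undergoes a 1,2-shift with inversion at the cobalt-bearing carbon while the O–H proton is lost, which forms the C4a–C5 bond and ring A and turns the cyclopentanol into a cyclohexanone; the new C5 methyl is expected to prefer to sit syn to the C–O bond and not over the ring CH2 in the bridged transition state, giving the 5R isomer cis to the angular methyl, which is also estimated to be the slightly more stable equatorial epimer (a minor 5-epimer is separable and can be re-equilibrated with DBU), and the closest known reaction type is the cobalt–salen, N-fluoropyridinium and silane radical–polar crossover semipinacol rearrangement of tertiary allylic alcohols with 1,1-disubstituted alkenes (tertiary cation equivalents), together with the related hydroalkoxylation of monosubstituted alkenes, neither shown for a secondary centre with expansion of an unstrained cyclopentanol.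

Step 4
Reactants: 7 (4aR,5R)-4a,5-dimethyl-4,4a,7,8-tetrahydronaphthalene-2,6(3H,5H)-dione
Product: 8 (4aR,5R,6S)-6-hydroxy-4a,5-dimethyl-4,4a,5,6,7,8-hexahydronaphthalen-2(3H)-one
Conditions: LiBH(s-Bu)3 (1.05 equiv), THF, −78 °C; then H2O
Reagents that add atoms: none
Why: Bulky trialkylborohydride reduction, in which the saturated ring A ketone reacts far faster at −78 °C than the beta,beta-disubstituted enone and the hydride enters along the equatorial trajectory on the face opposite the axial C4a methyl, giving the axial 6S alcohol cis to both methyls.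

Step 5
Reactants: 8 (4aR,5R,6S)-6-hydroxy-4a,5-dimethyl-4,4a,5,6,7,8-hexahydronaphthalen-2(3H)-one
Product: 9 (4aR,5R,6S)-6-hydroxy-4a,5-dimethyl-4,4a,5,6-tetrahydronaphthalen-2(3H)-one
Conditions: chloranil (1.3 equiv), t-BuOH, reflux
Reagents that add atoms: none
Why: Quinone dehydrogenation of an enone through its extended dienol (the method used for steroidal 4-en-3-ones), where only C8 carries gamma hydrogens because the other gamma carbon is quaternary, so hydride loss from C7 gives the linear dienone alone and leaves the secondary alcohol and all stereocentres untouched.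

Step 6
Reactants: 9 (4aR,5R,6S)-6-hydroxy-4a,5-dimethyl-4,4a,5,6-tetrahydronaphthalen-2(3H)-one
Product: 12 (4aS,5R,6S)-3,6-dihydroxy-4a,5-dimethyl-5,6-dihydronaphthalen-2(4aH)-one, via C3 hydroperoxide 10 (not isolated), via 2,3-dione keto tautomer 11 (not isolated)
Conditions: KOt-Bu (3 equiv), O2 (1 atm), THF/t-BuOH, −20 °C to 0 °C; then 1 M HCl
Reagents that add atoms: dioxygen, O=O
Why: Base-mediated enolate autoxidation (classical diosphenol synthesis), in which the C6 alkoxide blocks vinylogous deprotonation so the only enolate forms at C3, traps O2 as the hydroperoxide, loses hydroxide in a Kornblum–DeLaMare-type elimination to the 2,3-dione and enolises towards C4 to the conjugated diosphenol without touching a stereocentre.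

Step 7
Reactants: 12 (4aS,5R,6S)-3,6-dihydroxy-4a,5-dimethyl-5,6-dihydronaphthalen-2(4aH)-one
Product: 13 (4aS,5R,6S)-3-[(tert-butyldimethylsilyl)oxy]-6-hydroxy-4a,5-dimethyl-5,6-dihydronaphthalen-2(4aH)-one
Conditions: TBSCl (1.05 equiv), imidazole, CH2Cl2, 0 °C
Reagents that add atoms: tert-butyldimethylsilyl chloride, CC(C)(C)[Si](C)(C)Cl
Why: Chemoselective O-silylation, since the acidic enol OH of the diosphenol reacts much faster than the hindered pseudoaxial secondary alcohol next to the CHMe carbon, which stays free for acylation.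

Step 8
Reactants: 14 butanal; 15 formaldehyde (37% aqueous)
Product: 17 ethyl (2E,4E,6R)-6-(hydroxymethyl)octa-2,4-dienoate, via (S)-2-(hydroxymethyl)butanal 16 (not isolated)
Conditions: 15 (aq.), (R)-α,α-diphenylprolinol trimethylsilyl ether (10 mol%), pH 7 phosphate buffer, toluene, 20 °C; then organic extract added to (EtO)2P(O)CH2CH=CHCO2Et (2.5 equiv), LiOH·H2O, 4 Å molecular sieves, THF, 20 °C
Reagents that add atoms: triethyl (E)-4-phosphonocrotonate, CCOC(=O)/C=C/CP(=O)(OCC)OCC
Why: Enamine-catalysed enantioselective alpha-hydroxymethylation (organocatalytic cross-aldol with formaldehyde), in which the (R)-diarylprolinol silyl ether shields one enamine face and sets the stereocentre (S in 16, named 6R in the dienoate only because the CIP priorities change), followed by a vinylogous Horner–Wadsworth–Emmons olefination that gives the 2E,4E diene and traps the labile aldehyde before it can racemise or dehydrate.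

Step 9
Reactants: 17 ethyl (2E,4E,6R)-6-(hydroxymethyl)octa-2,4-dienoate
Product: 18 ethyl (2E,4E,6R)-6-{[(tert-butyldimethylsilyl)oxy]methyl}octa-2,4-dienoate
Conditions: TBSCl, imidazole, DMF, 20 °C
Reagents that add atoms: tert-butyldimethylsilyl chloride, CC(C)(C)[Si](C)(C)Cl
Why: Standard silyl ether protection of the primary alcohol so that the acid cannot self-esterify in step 11.

Step 10
Reactants: 18 ethyl (2E,4E,6R)-6-{[(tert-butyldimethylsilyl)oxy]methyl}octa-2,4-dienoate
Product: 19 (2E,4E,6R)-6-{[(tert-butyldimethylsilyl)oxy]methyl}octa-2,4-dienoic acid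
Conditions: LiOH·H2O, THF/MeOH/H2O, 20 °C; then 1 M HCl to pH 3, 0 °C
Reagents that add atoms: lithium hydroxide, [Li+].[OH-]
Why: Ester saponification, in which aqueous LiOH does not deprotonate the remote C6–H, so the stereocentre and the E,E geometry are kept and the primary TBS ether survives.

Step 11
Reactants: 13 (4aS,5R,6S)-3-[(tert-butyldimethylsilyl)oxy]-6-hydroxy-4a,5-dimethyl-5,6-dihydronaphthalen-2(4aH)-one; 19 (2E,4E,6R)-6-{[(tert-butyldimethylsilyl)oxy]methyl}octa-2,4-dienoic acid
Product: 21 (4aS,5R,6S)-3-[(tert-butyldimethylsilyl)oxy]-4a,5-dimethyl-2-oxo-2,4a,5,6-tetrahydronaphthalen-6-yl (2E,4E,6R)-6-{[(tert-butyldimethylsilyl)oxy]methyl}octa-2,4-dienoate, via mixed trichlorobenzoic anhydride 20 (not isolated)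
Conditions: 19 (1.5 equiv), 2,4,6-trichlorobenzoyl chloride, Et3N, toluene, 20 °C; then 13, DMAP, toluene, 20 °C to 40 °C
Reagents that add atoms: none
Why: Yamaguchi esterification through the mixed anhydride and DMAP acyl transfer, which suits hindered secondary alcohols, does not break the carbinol C–O bond (C6 stays S) and cannot acylate the silyl-masked diosphenol oxygen.

Step 12
Reactants: 21 bis-silyl ester from step 11
Product: 22 Septeremophilane E, (4aS,5R,6S)-3-hydroxy-4a,5-dimethyl-2-oxo-2,4a,5,6-tetrahydronaphthalen-6-yl (2E,4E,6R)-6-(hydroxymethyl)octa-2,4-dienoate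
Conditions: HF·pyridine, THF/pyridine, 0 °C to 20 °C
Reagents that add atoms: none
Why: Fluoride-mediated global desilylation, in which buffered HF·pyridine cleaves both the enol silyl ether and the primary TBS ether while the allylic dienoate ester and the trienone are stable.

## Compound list

1 | 2-methylcyclopentane-1,3-dione | CC1C(=O)CCC1=O | starting material
2 | but-3-en-2-one (methyl vinyl ketone) | CC(=O)C=C | starting material
3 | 2-methyl-2-(3-oxobutyl)cyclopentane-1,3-dione | CC(=O)CCC1(C)C(=O)CCC1=O | intermediate
4 | (3aS,7aS)-3a-hydroxy-7a-methylhexahydro-1H-indene-1,5(4H)-dione | C[C@]12CCC(=O)C[C@@]1(O)CCC2=O | intermediate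
5 | (S)-7a-methyl-2,3,7,7a-tetrahydro-1H-indene-1,5(6H)-dione | C[C@]12CCC(=O)C=C1CCC2=O | intermediate
6 | (1R,7aS)-1-ethenyl-1-hydroxy-7a-methyl-1,2,3,6,7,7a-hexahydro-5H-inden-5-one | C[C@]12CCC(=O)C=C1CC[C@@]2(O)C=C | intermediate
7 | (4aR,5R)-4a,5-dimethyl-4,4a,7,8-tetrahydronaphthalene-2,6(3H,5H)-dione | O=C1CCC2=CC(=O)CC[C@]2(C)[C@H]1C | intermediate
8 | (4aR,5R,6S)-6-hydroxy-4a,5-dimethyl-4,4a,5,6,7,8-hexahydronaphthalen-2(3H)-one | O[C@H]1CCC2=CC(=O)CC[C@]2(C)[C@H]1C | intermediate
9 | (4aR,5R,6S)-6-hydroxy-4a,5-dimethyl-4,4a,5,6-tetrahydronaphthalen-2(3H)-one | O[C@H]1C=CC2=CC(=O)CC[C@]2(C)[C@H]1C | intermediate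
10 | (4aR,5R,6S)-3-hydroperoxy-6-hydroxy-4a,5-dimethyl-4,4a,5,6-tetrahydronaphthalen-2(3H)-one (both C3 epimers) | O[C@H]1C=CC2=CC(=O)C(OO)C[C@]2(C)[C@H]1C | intermediate
11 | (4aR,5R,6S)-6-hydroxy-4a,5-dimethyl-4a,5-dihydronaphthalene-2,3(4H,6H)-dione | O[C@H]1C=CC2=CC(=O)C(=O)C[C@]2(C)[C@H]1C | intermediate
12 | (4aS,5R,6S)-3,6-dihydroxy-4a,5-dimethyl-5,6-dihydronaphthalen-2(4aH)-one | O[C@H]1C=CC2=CC(=O)C(O)=C[C@]2(C)[C@H]1C | intermediate
13 | (4aS,5R,6S)-3-[(tert-butyldimethylsilyl)oxy]-6-hydroxy-4a,5-dimethyl-5,6-dihydronaphthalen-2(4aH)-one | O[C@H]1C=CC2=CC(=O)C(O[Si](C)(C)C(C)(C)C)=C[C@]2(C)[C@H]1C | intermediate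
14 | butanal | CCCC=O | starting material
15 | formaldehyde | C=O | starting material
16 | (S)-2-(hydroxymethyl)butanal | CC[C@H](C=O)CO | intermediate
17 | ethyl (2E,4E,6R)-6-(hydroxymethyl)octa-2,4-dienoate | CC[C@H](/C=C/C=C/C(=O)OCC)CO | intermediate
18 | ethyl (2E,4E,6R)-6-{[(tert-butyldimethylsilyl)oxy]methyl}octa-2,4-dienoate | CC[C@H](/C=C/C=C/C(=O)OCC)CO[Si](C)(C)C(C)(C)C | intermediate
19 | (2E,4E,6R)-6-{[(tert-butyldimethylsilyl)oxy]methyl}octa-2,4-dienoic acid | CC[C@H](/C=C/C=C/C(=O)O)CO[Si](C)(C)C(C)(C)C | intermediate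
20 | (2E,4E,6R)-6-{[(tert-butyldimethylsilyl)oxy]methyl}octa-2,4-dienoic 2,4,6-trichlorobenzoic anhydride | CC[C@H](/C=C/C=C/C(=O)OC(=O)c1c(Cl)cc(Cl)cc1Cl)CO[Si](C)(C)C(C)(C)C | intermediate
21 | (4aS,5R,6S)-3-[(tert-butyldimethylsilyl)oxy]-4a,5-dimethyl-2-oxo-2,4a,5,6-tetrahydronaphthalen-6-yl (2E,4E,6R)-6-{[(tert-butyldimethylsilyl)oxy]methyl}octa-2,4-dienoate | CC[C@H](/C=C/C=C/C(=O)O[C@H]1C=CC2=CC(=O)C(O[Si](C)(C)C(C)(C)C)=C[C@]2(C)[C@H]1C)CO[Si](C)(C)C(C)(C)C | intermediate
22 | Septeremophilane E | CC[C@H](/C=C/C=C/C(=O)O[C@H]1C=CC2=CC(=O)C(O)=C[C@]2(C)[C@H]1C)CO | target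

## Step count and risks

Total step count: 12 (steps 1–7 for the core, 8–10 for the acid, 11–12 for coupling and deprotection).
Longest linear sequence: 9 steps (steps 1–7, 11, 12, from compound 1).

**Step 3 (proposed new ring expansion).** The alkylcobalt intermediate could close to an oxirane through the neighbouring hydroxyl instead of undergoing the 1,2-shift, the ring CH2 could migrate instead of the quaternary carbon, or the C5 epimer ratio could be poor. The fallback uses known chemistry, sets out from 6 and comes back at 7. Hydroxyl-directed epoxidation of the vinyl group (VO(acac)2, t-BuOOH, CH2Cl2) gives the epoxy alcohol (1S,7aS)-1-hydroxy-7a-methyl-1-(oxiran-2-yl)-1,2,3,6,7,7a-hexahydro-5H-inden-5-one F1. BF3·OEt2 (CH2Cl2, −78 °C) then triggers the established semipinacol rearrangement of a tertiary alpha-hydroxy epoxide, with the ring carbon migrating anti to the opening C–O bond, and gives the ring-expanded beta-hydroxy ketone (4aR)-5-(hydroxymethyl)-4a-methyl-4,4a,7,8-tetrahydronaphthalene-2,6(3H,5H)-dione F2. MsCl and Et3N followed by DBU give the exocyclic enone (4aS)-4a-methyl-5-methylidene-4,4a,7,8-tetrahydronaphthalene-2,6(3H,5H)-dione F3. Conjugate reduction of this unhindered enone with [(Ph3P)CuH]6 (toluene, then aqueous work-up), with protonation on the face away from the angular methyl, returns 7.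

**Step 2 (chemoselective vinyl addition).** The Grignard reagent could also attack the enone carbonyl or enolise the ketone. The fallback sets out from 5 and comes back at 6. HC(OEt)3 and TsOH (cat.) in EtOH mask the enone as the dienol ether (S)-5-ethoxy-7a-methyl-2,6,7,7a-tetrahydro-1H-inden-1-one F4, as is done for steroidal enediones. Vinylmagnesium bromide can then only add to the remaining ketone and gives (1R,7aS)-5-ethoxy-1-ethenyl-7a-methyl-2,6,7,7a-tetrahydro-1H-inden-1-ol F5. Dilute aqueous oxalic acid in THF unmasks the enone and returns 6.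

**Step 6 (autoxidation to the diosphenol).** The diosphenolate could be over-oxidised or cleaved by O2 and base. The fallback sets out from 9 and comes back at 12. LiN(SiMe3)2 (2.2 equiv, THF, −78 °C) followed by 2-(phenylsulfonyl)-3-phenyloxaziridine (Davis enolate hydroxylation) gives (4aR,5R,6S)-3,6-dihydroxy-4a,5-dimethyl-4,4a,5,6-tetrahydronaphthalen-2(3H)-one F6 as a C3 epimer mixture. Cu(OAc)2 (cat.) with air in MeOH oxidises this acyloin to the 1,2-dione, which enolises to 12, and the allylic C6 alcohol is left alone.

Further compounds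
F1 | step 3 | (1S,7aS)-1-hydroxy-7a-methyl-1-(oxiran-2-yl)-1,2,3,6,7,7a-hexahydro-5H-inden-5-one (either oxirane epimer) | C[C@]12CCC(=O)C=C1CC[C@@]2(O)C1CO1
F2 | step 3 | (4aR)-5-(hydroxymethyl)-4a-methyl-4,4a,7,8-tetrahydronaphthalene-2,6(3H,5H)-dione (C5 epimers) | O=C1CCC2=CC(=O)CC[C@]2(C)C1CO
F3 | step 3 | (4aS)-4a-methyl-5-methylidene-4,4a,7,8-tetrahydronaphthalene-2,6(3H,5H)-dione | O=C1CCC2=CC(=O)CC[C@]2(C)C1=C
F4 | step 2 | (S)-5-ethoxy-7a-methyl-2,6,7,7a-tetrahydro-1H-inden-1-one | C[C@]12CCC(OCC)=CC1=CCC2=O
F5 | step 2 | (1R,7aS)-5-ethoxy-1-ethenyl-7a-methyl-2,6,7,7a-tetrahydro-1H-inden-1-ol | C[C@]12CCC(OCC)=CC1=CC[C@@]2(O)C=C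
F6 | step 6 | (4aR,5R,6S)-3,6-dihydroxy-4a,5-dimethyl-4,4a,5,6-tetrahydronaphthalen-2(3H)-one (C3 epimers) | O[C@H]1C=CC2=CC(=O)C(O)C[C@]2(C)[C@H]1C
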